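**Retrosynthetic overview**

1. The target (3β-acetoxy-9α-hydroxylabd-13-en-15,16-olide) is cut at the acetate (made last), at C13=C14 of the butenolide (ring-closing metathesis of an acrylate) and at C11–C12 (SN2 opening of a 9α,11-epoxide by dilithiated methallyl alcohol); the epoxide comes from a C9 ketone by methylenation and α-face epoxidation.
2. The 3β-hydroxy-9-ketone decalin is traced to a 3,9-dione that carries a 7α-isopropenyl group, a traceless stereocontrol element inherited from (R)-carvone and removed by dealkenylative hydrogenation.
3. Ring A is disconnected at C1–C10 and C2–C3 in one operation: an anionic [4+2] Michael–Dieckmann annulation of a C10 enolate and a C3 methyl ester with methyl acrylate as the C1–C2 unit; the monocyclic precursor comes from 6-methylcarvone by a Mukaiyama–Michael addition that forms C4–C5.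
4. Enabling feature: in ring A, C10 is the α-carbon of the C9 carbonyl and C3 is an oxygenated carbon next to the quaternary C4, so C10 (enolate) and C3 (non-enolisable ester) form a donor/acceptor pair joined by C5–C4 that a two-carbon Michael acceptor can bridge; the C8 methyl blocks the other α-side of C9.
5. Ring order: ring B (bought with carvone), then ring A (step 3), then the butenolide (step 11).

Key step: step 3

Remark: labdane numbering is used for all intermediates (ring A = C1–C5 and C10, ring B = C5–C10, side chain C11–C16; α is the face opposite to the C10 methyl). Compound 2 is carried forward as its major trans epimer; the configuration at C8 is reset in steps 3 and 4.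

**Step 1**
Reactants: 1 (R)-(−)-carvone
Product: 2 trans-6-methylcarvone
Conditions: LiN(i-Pr)2, THF, −78 °C; MeI, −78 → 0 °C
Reagents that add atoms: iodomethane, CI
Why: Kinetic α′-deprotonation of the enone and enolate alkylation should place the future C8 methyl trans to the isopropenyl group; this centre stays epimerisable and is corrected later.

**Step 2**
Reactants: 2 trans-6-methylcarvone; 3 1-methoxy-2-methyl-1-(trimethylsilyloxy)prop-1-ene
Product: 4 methyl 2-methyl-2-[(1R,4S,5R)-2,4-dimethyl-5-(prop-1-en-2-yl)-3-(trimethylsilyloxy)cyclohex-2-en-1-yl]propanoate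
Conditions: Me3SiOTf (5 mol %), CH2Cl2, −78 °C; Et3N quench
Reagents that add atoms: none
Why: A Mukaiyama–Michael addition with silyl transfer should form C4–C5 by axial attack on the β-carbon anti to the isopropenyl group (C5 trans to C7, as in conjugate additions to carvone) and trap the enolate as the regiodefined C9=C10 silyl enol ether.

**Step 3**
Reactants: 4 silyl enol ether; 5 methyl acrylate
Product: 8 methyl 3,9-dioxo-7α-(prop-1-en-2-yl)-4,4,8α,10β-tetramethyl-trans-decalin-2-carboxylate, via potassium enolate 6 (not isolated), via ester enolate 7 (not isolated)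
Conditions: KOt-Bu (1.0 equiv), THF, −20 °C; 5 (slow addition), −78 → 0 °C; then KOt-Bu (0.2 equiv), t-BuOH, 23 °C; aq. NH4Cl
Reagents that add atoms: none
Why: KOt-Bu cleaves the O–Si bond and releases the tetrasubstituted potassium enolate 6 regiospecifically at C10; its conjugate addition to methyl acrylate forms C1–C10 and gives ester enolate 7, which attacks the C3 ester carbonyl (addition–elimination with loss of methoxide) to form C2–C3, the acidic β-keto ester being deprotonated as the thermodynamic sink. The closest known reaction type is the Michael–Dieckmann (Michael–Claisen) [4+2] annulation of ketone enolates with acrylates, a Michael-initiated ring closure. Ring A is closed in the 6-(enolexo)-exo-trig mode. C10 is controlled by the C5 substituent, which lies pseudoaxial in the enolate to avoid allylic 1,2-strain with the C10 methyl, so the acrylate should enter from the opposite α face (C1 trans to C4, methyl β, hence a trans ring fusion); C8 is equilibrated through its enolate to the equatorial α-methyl, which avoids the 1,3-diaxial contact with the 10β-methyl, and C2 is inconsequential because its ester is removed in step 4. The step needs reaction at C10 rather than C8 and ring closure onto C3 rather than oligomerisation or α,α′-annulation: the silyl enol ether from step 2 fixes the enolate position, the quaternary C4 makes the C3 ester non-enolisable, the C8 methyl makes the alternative bridged β-diketone non-enolisable and therefore reversible, and slow addition of the acrylate at −78 °C with fast intramolecular acylation should keep oligomerisation down.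

**Step 4**
Reactants: 8 β-keto ester
Product: 9 7α-(prop-1-en-2-yl)-4,4,8α,10β-tetramethyl-trans-decalin-3,9-dione
Conditions: LiCl, DMSO, H2O, 150 °C
Reagents that add atoms: none
Why: Krapcho dealkoxycarbonylation (chloride SN2 at the ester methyl, then decarboxylation of the β-keto carboxylate) should remove the activating ester; any residual 8β-epimer should equilibrate to the 8α-methyl under these conditions.

**Step 5**
Reactants: 9 dione
Product: 10 3β-hydroxy-7α-(prop-1-en-2-yl)-4,4,8α,10β-tetramethyl-trans-decalin-9-one
Conditions: NaBH4, MeOH/CH2Cl2, −78 → −40 °C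
Reagents that add atoms: none
Why: Chemoselective hydride reduction should occur at C3 because C9 is flanked by the quaternary C10 and the C8 methine and is screened by the 10β-methyl on one face and the axial 7α-isopropenyl on the other; axial hydride delivery from the α face, away from the axial 4β-methyl, should give the equatorial 3β-alcohol, as in reductions of 4,4-dimethyl-3-oxo terpenoids.

**Step 6**
Reactants: 10 hydroxy ketone
Product: 11 3β-hydroxy-4,4,8α,10β-tetramethyl-trans-decalin-9-one
Conditions: O3, MeOH, −78 °C; then FeSO4·7H2O, PhSH, −78 → 23 °C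
Reagents that add atoms: none
Why: Dealkenylative hydrogenation: ozonolysis in methanol gives the α-methoxy hydroperoxide, divalent iron cleaves the O–O bond, β-scission of the alkoxyl radical expels methyl acetate, and the secondary C7 radical takes hydrogen from the thiol; no other stereocentre is touched.

**Step 7**
Reactants: 11 hydroxy ketone
Product: 12 4,4,8α,10β-tetramethyl-9-methylidene-trans-decalin-3β-ol
Conditions: Ph3PCH3Br (4 equiv), KOt-Bu (4 equiv), toluene, 90 °C
Reagents that add atoms: methyltriphenylphosphonium bromide, C[P+](c1ccccc1)(c1ccccc1)c1ccccc1.[Br-]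
Why: Wittig methylenation with hot KOt-Bu-generated ylide is the established way to olefinate ketones flanked by quaternary carbons; the excess ylide covers the free hydroxyl, and C8 is already the thermodynamic epimer.

**Step 8**
Reactants: 12 exocyclic alkene
Product: 13 9α,11-epoxy-4,4,8α,10β-tetramethyl-trans-decalin-3β-ol (spiro-epoxide)
Conditions: mCPBA, NaHCO3, CH2Cl2, 0 °C
Reagents that add atoms: 3-chloroperoxybenzoic acid, OOC(=O)c1cccc(Cl)c1
Why: Prilezhaev epoxidation should occur from the α face because the axial 10β-methyl screens the β face of the exocyclic alkene; this sets C9 with oxygen α (axial) and C11 β (equatorial).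

**Step 9**
Reactants: 13 spiro-epoxide; 14 2-methylprop-2-en-1-ol
Product: 16 9β-[3-(hydroxymethyl)but-3-en-1-yl]-4,4,8α,10β-tetramethyl-trans-decalin-3β,9α-diol, via lithium 2-(lithiomethyl)prop-2-en-1-olate 15 (not isolated)
Conditions: 14, n-BuLi (2 equiv per 14), TMEDA, Et2O, 0 → 23 °C; then 13, THF, −78 → 23 °C; aq. NH4Cl
Reagents that add atoms: none
Why: SN2 opening of the 2,2-disubstituted epoxide at the primary C11 by the allylic carbon of the dilithio reagent (a symmetrical allyl nucleophile, so no regiochemical issue) forms C11–C12; the C9–O bond is not touched, so the 9α-hydroxyl is retained.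

**Step 10**
Reactants: 16 triol
Product: 17 4-[3β,9α-dihydroxy-4,4,8α,10β-tetramethyl-trans-decalin-9β-yl]-2-methylidenebutyl prop-2-enoate
Conditions: CH2=CHCOCl (1.05 equiv), Et3N, CH2Cl2, −78 °C
Reagents that add atoms: acryloyl chloride, C=CC(Cl)=O
Why: O-Acylation should be selective for the primary allylic alcohol over the secondary C3 hydroxyl next to the gem-dimethyl group and the tertiary C9 hydroxyl.

**Step 11**
Reactants: 17 acrylate
Product: 18 3β,9α-dihydroxylabd-13-en-15,16-olide
Conditions: second-generation Grubbs catalyst (H2IMes)(PCy3)Cl2Ru=CHPh (5 mol %), CH2Cl2, 40 °C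
Reagents that add atoms: none
Why: Ring-closing metathesis between the acrylate and the 1,1-disubstituted alkene should give the β-substituted butenolide with loss of ethene; free hydroxyls are tolerated.

**Step 12**
Reactants: 18 dihydroxy butenolide
Product: 19 3β-acetoxy-9α-hydroxylabd-13-en-15,16-olide (target)
Conditions: Ac2O, pyridine, DMAP (cat.), 23 °C
Reagents that add atoms: acetic anhydride, CC(=O)OC(C)=O
Why: DMAP-catalysed acetylation should esterify the secondary 3β-hydroxyl while the hindered tertiary 9α-hydroxyl stays free.

**Compound list**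

1 | (R)-(−)-carvone, (5R)-2-methyl-5-(prop-1-en-2-yl)cyclohex-2-en-1-one | CC1=CC[C@H](CC1=O)C(C)=C | starting material
2 | trans-6-methylcarvone, (5R,6S)-2,6-dimethyl-5-(prop-1-en-2-yl)cyclohex-2-en-1-one | C[C@@H]1C(=O)C(C)=CC[C@H]1C(C)=C | intermediate
3 | 1-methoxy-2-methyl-1-(trimethylsilyloxy)prop-1-ene (dimethylketene methyl trimethylsilyl acetal) | COC(O[Si](C)(C)C)=C(C)C | starting material
4 | methyl 2-methyl-2-[(1R,4S,5R)-2,4-dimethyl-5-(prop-1-en-2-yl)-3-(trimethylsilyloxy)cyclohex-2-en-1-yl]propanoate (ester side chain trans to isopropenyl) | C[C@@H]1C(O[Si](C)(C)C)=C(C)[C@H](C(C)(C)C(=O)OC)C[C@H]1C(C)=C | intermediate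
5 | methyl acrylate | C=CC(=O)OC | starting material
6 | potassium enolate of 4 (O–K in place of O–SiMe3) | C[C@@H]1C(O[K])=C(C)[C@H](C(C)(C)C(=O)OC)C[C@H]1C(C)=C | intermediate (not isolated)
7 | Michael adduct as potassium ester enolate (C10 quaternary; new chain trans to the C5 side chain) | C[C@@H]1C(=O)[C@@](C)(CC=C(OC)O[K])[C@H](C(C)(C)C(=O)OC)C[C@H]1C(C)=C | intermediate (not isolated)
8 | methyl 3,9-dioxo-7α-(prop-1-en-2-yl)-4,4,8α,10β-tetramethyl-trans-decalin-2-carboxylate (5α-H; C2 epimers and enol form) | COC(=O)C1C[C@]2(C)C(=O)[C@H](C)[C@H](C(C)=C)C[C@H]2C(C)(C)C1=O | intermediate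
9 | 7α-(prop-1-en-2-yl)-4,4,8α,10β-tetramethyl-trans-decalin-3,9-dione (5α-H) | O=C1CC[C@]2(C)C(=O)[C@H](C)[C@H](C(C)=C)C[C@H]2C1(C)C | intermediate
10 | 3β-hydroxy-7α-(prop-1-en-2-yl)-4,4,8α,10β-tetramethyl-trans-decalin-9-one | O[C@H]1CC[C@]2(C)C(=O)[C@H](C)[C@H](C(C)=C)C[C@H]2C1(C)C | intermediate
11 | 3β-hydroxy-4,4,8α,10β-tetramethyl-trans-decalin-9-one | O[C@H]1CC[C@]2(C)C(=O)[C@H](C)CC[C@H]2C1(C)C | intermediate
12 | 4,4,8α,10β-tetramethyl-9-methylidene-trans-decalin-3β-ol | O[C@H]1CC[C@]2(C)C(=C)[C@H](C)CC[C@H]2C1(C)C | intermediate
13 | 9α,11-epoxy-4,4,8α,10β-tetramethyl-trans-decalin-3β-ol (spiro-oxirane, oxygen on the α face) | O[C@H]1CC[C@]2(C)[C@@]3(CO3)[C@H](C)CC[C@H]2C1(C)C | intermediate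
14 | 2-methylprop-2-en-1-ol (methallyl alcohol) | CC(=C)CO | starting material
15 | lithium 2-(lithiomethyl)prop-2-en-1-olate | [Li]CC(=C)CO[Li] | intermediate (not isolated)
16 | 9β-[3-(hydroxymethyl)but-3-en-1-yl]-4,4,8α,10β-tetramethyl-trans-decalin-3β,9α-diol | O[C@H]1CC[C@]2(C)[C@@](O)(CCC(=C)CO)[C@H](C)CC[C@H]2C1(C)C | intermediate
17 | 4-[3β,9α-dihydroxy-4,4,8α,10β-tetramethyl-trans-decalin-9β-yl]-2-methylidenebutyl prop-2-enoate | O[C@H]1CC[C@]2(C)[C@@](O)(CCC(=C)COC(=O)C=C)[C@H](C)CC[C@H]2C1(C)C | intermediate
18 | 3β,9α-dihydroxylabd-13-en-15,16-olide | O[C@H]1CC[C@]2(C)[C@@](O)(CCC3=CC(=O)OC3)[C@H](C)CC[C@H]2C1(C)C | intermediate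
19 | 3β-acetoxy-9α-hydroxylabd-13-en-15,16-olide | CC(=O)O[C@H]1CC[C@@]2(C)[C@@H](CC[C@@H](C)[C@]2(O)CCC2=CC(=O)OC2)C1(C)C | target

**Step count and risks**

Total step count: 12. Longest linear sequence: 12 steps, from 1 to 19.

Steps most likely to fail:

Step 3. The hindered tetrasubstituted enolate may add too slowly, so that anionic oligomerisation of the acrylate by the ester enolate and proton exchange between the regioisomeric ketone enolates take over. The fallback sets out from 4: the enolate is released with KOt-Bu as before and trapped with phenyl vinyl sulfone, whose α-sulfonyl carbanion does not propagate. On warming, this carbanion should acylate on the C3 ester and give the β-keto sulfone F1. Reductive desulfonylation with aluminium amalgam (Al/Hg) in aqueous THF should then give dione 9, where the route is rejoined; step 4 is not needed.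

Step 9. The strongly basic dilithio reagent may isomerise the epoxide to an allylic alcohol by deprotonation, and SN2 attack at the neopentyl-type C11 may be too slow. The fallback sets out from 13 and uses a softer copper-mediated opening with (furan-3-ylmethyl)magnesium chloride (from 3-(chloromethyl)furan and Mg; CuI cat., THF, −30 °C), which should give the furan diol F2. Sensitised photo-oxygenation (O2, rose bengal, light, i-Pr2NEt, CH2Cl2, −78 °C), in which the hindered base removes the less hindered α-hydrogen of the endoperoxide, should give the 16-hydroxybutenolide F3. Reduction with NaBH4 in ethanol should give 18, where the route is rejoined; steps 10 and 11 are not needed.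

Step 8. The peracid may attack the exocyclic alkene with poor or reversed facial selectivity (oxygen delivered to the β face), which would give the C9 epimer. The fallback sets out from 12 and inverts the facial outcome: NBS in aqueous acetone places the electrophile on the face the peracid preferred, and water opens the bromonium ion at the tertiary C9 from the opposite face to give the bromohydrin F4. Closure with K2CO3 in methanol should then give epoxide 13, where the route is rejoined.

**Further compounds**

F1 | step 3 | 2-(phenylsulfonyl)-7α-(prop-1-en-2-yl)-4,4,8α,10β-tetramethyl-trans-decalin-3,9-dione (C2 epimers) | O=C1C(S(=O)(=O)c3ccccc3)C[C@]2(C)C(=O)[C@H](C)[C@H](C(C)=C)C[C@H]2C1(C)C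
F2 | step 9 | 15,16-epoxylabda-13(16),14-diene-3β,9α-diol (3-substituted furan) | O[C@H]1CC[C@]2(C)[C@@](O)(CCc3ccoc3)[C@H](C)CC[C@H]2C1(C)C
F3 | step 9 | 3β,9α,16-trihydroxylabd-13-en-15,16-olide (C16 epimers) | O[C@H]1CC[C@]2(C)[C@@](O)(CCC3=CC(=O)OC3O)[C@H](C)CC[C@H]2C1(C)C
F4 | step 8 | 9β-(bromomethyl)-4,4,8α,10β-tetramethyl-trans-decalin-3β,9α-diol | O[C@H]1CC[C@]2(C)[C@@](O)(CBr)[C@H](C)CC[C@H]2C1(C)C
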